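**Retrosynthetic overview**

- The strategy rests on the trisubstituted C2=C3 olefin of the 11-membered carbocycle, which must be cis within the ring (C1 and C4 on the same side). Ring numbering: C1 (CH2) to C11 (quaternary carbon with CH3 and the C12–C16 dienyl chain); C3 carries C18H2OH, C7 a CH3, C8 the ester. The olefin is brought in as a (Z)-alkenyl iodide at C3 and the ring is closed at C3–C4.
- Late stage: target ⇐ C18 desilylation ⇐ Mitsunobu inversion and esterification at C8 ⇐ C8-hydroxyl-directed epoxidation of C6=C7 ⇐ macrocyclic (8S)-alcohol.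
- Ring closure: hydroboration of the terminal C4=C5 olefin and intramolecular B-alkyl Suzuki coupling with the C3 iodide. The 11-membered ring is the only carbocycle and forms here; the oxirane follows in step 16.
- Acyclic precursor: C8–C9 by catalytic asymmetric addition of an (E)-alkenylzinc (from a C9≡C10 alkyne) to (2E)-2-methylpenta-2,4-dienal, which sets C8; the Z-iodide comes from an iodo-Wittig reaction at the C2 aldehyde.
- C11: set by Pd-catalysed decarboxylative asymmetric allylation of a 2-methylcyclopentanone; Eschenmoser–Tanabe fragmentation of the derived epoxy ketone opens this auxiliary ring and releases the C9≡C10 alkyne and the C2 aldehyde together.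

Key step: step 14

**Remarks (assumptions on the chemistry)**

- The locants of the overview are used for all intermediates.
- The (R)-phosphinooxazoline ligand in step 2 is assumed to give the (R)-ketone, by analogy with the established (S)-ligand to (S)-ketone correlation for 2-allyl-2-methylcycloalkanones; should the sense be opposite, the (S)-ligand is used.
- The epoxy ketone of step 6 is used as a mixture of epoxide diastereomers, because both epoxide carbons lose their stereochemistry in step 7.
- The starting materials, the phosphinooxazoline ligand and (−)-MIB, (2S)-(−)-3-exo-(morpholino)isoborneol, are taken as purchasable.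

**Route**

Step 1
Reactants: 1 diallyl adipate
Product: 3 allyl 1-methyl-2-oxocyclopentane-1-carboxylate (racemic), via sodium keto ester enolate 2 (not isolated)
Conditions: NaH, THF, 40 °C; then MeI, rt
Reagents that add atoms: iodomethane, CI
Why: Dieckmann condensation of the symmetrical diester gives the stabilised β-keto ester enolate, which is C-methylated in the same flask; the new centre is racemic on purpose because it is re-formed under catalyst control in step 2.

Step 2
Reactants: 3 allyl 1-methyl-2-oxocyclopentane-1-carboxylate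
Product: 4 (2R)-2-allyl-2-methylcyclopentan-1-one
Conditions: Pd2(dba)3 (2.5 mol%), (R)-t-BuPHOX (6 mol%), toluene, 25 °C
Reagents that add atoms: none
Why: Decarboxylative asymmetric allylic alkylation (Tsuji allylation with a chiral phosphinooxazoline): either enantiomer of 3 ionises and loses CO2 to the same allylpalladium enolate, and ligand-controlled allyl transfer to one enolate face sets the quaternary C11 centre as (R) in a stereoconvergent way.

Step 3
Reactants: 4 (2R)-2-allyl-2-methylcyclopentan-1-one
Product: 6 2-[(1R)-1-methyl-2-oxocyclopentyl]acetaldehyde, via diol 5 (not isolated)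
Conditions: OsO4 (cat.), NaIO4, 2,6-lutidine, dioxane/H2O, rt
Reagents that add atoms: osmium tetroxide, O=[Os](=O)(=O)=O; sodium periodate, [Na+].[O-]I(=O)(=O)=O
Why: Lemieux–Johnson cleavage: the only olefin is dihydroxylated and the diol is cleaved by periodate to the C13 aldehyde; the quaternary centre cannot epimerise.

Step 4
Reactants: 6 2-[(1R)-1-methyl-2-oxocyclopentyl]acetaldehyde; 7 diethyl (2-methylprop-2-en-1-yl)phosphonate
Product: 9 (2R)-2-methyl-2-[(2E)-4-methylpenta-2,4-dien-1-yl]cyclopentan-1-one, via lithiated phosphonate 8 (not isolated)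
Conditions: 7, n-BuLi, THF, −78 °C; then 6; HMPA, −78 °C → rt
Reagents that add atoms: none
Why: Horner–Wadsworth–Emmons olefination with an allylic phosphonate anion: the aldehyde reacts in preference to the hindered α-quaternary ketone, and elimination from the equilibrated β-oxido phosphonate gives the conjugated (E)-1,3-diene of the side chain.

Step 5
Reactants: 9 (2R)-2-methyl-2-[(2E)-4-methylpenta-2,4-dien-1-yl]cyclopentan-1-one
Product: 11 (5S)-5-methyl-5-[(2E)-4-methylpenta-2,4-dien-1-yl]cyclopent-2-en-1-one, via lithium enolate 10 (not isolated)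
Conditions: LiN(iPr)2, THF, −78 °C; then PhS(Cl)=N-t-Bu, −78 °C
Reagents that add atoms: none
Why: Mukaiyama dehydrogenation: the single enolisable position gives one enolate, which is sulfenylated by the sulfinimidoyl chloride and undergoes syn-elimination at low temperature to the enone, with no palladium present that could engage the diene (the descriptor changes from R to S only through ligand priorities).

Step 6
Reactants: 11 (5S)-5-methyl-5-[(2E)-4-methylpenta-2,4-dien-1-yl]cyclopent-2-en-1-one
Product: 12 (3S)-3-methyl-3-[(2E)-4-methylpenta-2,4-dien-1-yl]-6-oxabicyclo[3.1.0]hexan-2-one (both epoxide diastereomers)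
Conditions: H2O2 (30% aq.), NaOH (cat.), MeOH, 0 °C
Reagents that add atoms: hydrogen peroxide, OO
Why: Weitz–Scheffer nucleophilic epoxidation: hydroperoxide adds only to the electron-poor enone and leaves the electron-rich diene untouched; the epoxide configuration is irrelevant.

Step 7
Reactants: 12 (3S)-3-methyl-3-[(2E)-4-methylpenta-2,4-dien-1-yl]-6-oxabicyclo[3.1.0]hexan-2-one
Product: 14 (3S,5E)-3-ethynyl-3,7-dimethylocta-5,7-dienal, via sulfonylhydrazone 13 (not isolated)
Conditions: 2,4-(O2N)2C6H3SO2NHNH2, THF, −20 °C; then pyridine, 0 °C → rt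
Reagents that add atoms: none
Why: Eschenmoser–Tanabe fragmentation: the arenesulfonylhydrazone of the α,β-epoxy ketone opens the epoxide and fragments with loss of N2 and sulfinate, turning the carbonyl and α-carbons into the C9≡C10 alkyne and the β-carbon into the C2 aldehyde; the dinitroarene sulfonyl group allows this at low temperature, as is needed when an aldehyde is formed.

Step 8
Reactants: 14 (3S,5E)-3-ethynyl-3,7-dimethylocta-5,7-dienal; 15 ethyl (triphenylphosphoranylidene)acetate
Product: 17 ethyl (2Z,5S,7E)-5-ethynyl-2-iodo-5,9-dimethyldeca-2,7,9-trienoate, via iodo ylide 16 (not isolated)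
Conditions: 15, NIS, MeCN, −20 °C; then 14, −20 °C → rt
Reagents that add atoms: N-iodosuccinimide, O=C1CCC(=O)N1I
Why: Wittig olefination with a stabilised α-iodo ylide (made by iodination of the ester ylide, kept in slight excess over NIS): the ester ends up trans to the chain, which is the (Z)-α-iodo enoate with iodine cis to C1; the minor E isomer is removed by chromatography.

Step 9
Reactants: 17 ethyl (2Z,5S,7E)-5-ethynyl-2-iodo-5,9-dimethyldeca-2,7,9-trienoate
Product: 18 (2Z,5S,7E)-5-ethynyl-2-iodo-5,9-dimethyldeca-2,7,9-trien-1-ol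
Conditions: i-Bu2AlH, CH2Cl2, −78 °C
Reagents that add atoms: none
Why: 1,2-Reduction of the enoate by the aluminium hydride at low temperature leaves the C–I bond, the alkyne and the diene intact and keeps the olefin geometry.

Step 10
Reactants: 18 (2Z,5S,7E)-5-ethynyl-2-iodo-5,9-dimethyldeca-2,7,9-trien-1-ol
Product: 19 tert-butyldiphenylsilyl ether of 18
Conditions: TBDPSCl, imidazole, CH2Cl2, 0 °C → rt
Reagents that add atoms: tert-butyl(chloro)diphenylsilane, CC(C)(C)[Si](Cl)(c1ccccc1)c1ccccc1
Why: Standard silylation of the primary allylic alcohol; the robust silyl ether survives every later step up to the final fluoride treatment.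

Step 11
Reactants: 20 acrolein; 21 2-(triphenylphosphoranylidene)propanal
Product: 22 (2E)-2-methylpenta-2,4-dienal
Conditions: toluene, 60 °C, sealed vessel (20 in excess, trace hydroquinone)
Reagents that add atoms: none
Why: Wittig reaction of a formyl-stabilised ylide, which gives the (E)-2-methyl enal (CHO trans to the vinyl group); excess acrolein suppresses a second olefination of the product.

Step 12
Reactants: 19 tert-butyldiphenylsilyl ether of 18; 22 (2E)-2-methylpenta-2,4-dienal
Product: 25 acyclic (8S,11S) C8 carbinol, via alkenylborane 23 (not isolated), via alkenylzinc 24 (not isolated)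
Conditions: Cy2BH (from BH3·SMe2 and cyclohexene), toluene, 0 °C → rt; Me2Zn, −78 °C; (−)-MIB (5 mol%), then 22, −10 °C
Reagents that add atoms: none
Why: Catalytic asymmetric alkenylzinc addition: syn-hydroboration of the terminal alkyne (much faster than attack on the 1,1-disubstituted diene terminus or the iodoalkene) gives the (E)-alkenylborane, boron–zinc exchange gives the alkenylzinc, and the zinc aminoalkoxide of (−)-MIB directs addition to the Si face of the α-branched enal, so that C8 is set as (S) (epimeric to the target, as step 16 requires) and any minor C11 enantiomer becomes a separable diastereomer.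

Step 13
Reactants: 25 acyclic (8S,11S) C8 carbinol
Product: 26 triethylsilyl ether of 25 (cyclisation precursor)
Conditions: TESCl, imidazole, DMAP (cat.), CH2Cl2, 0 °C
Reagents that add atoms: chlorotriethylsilane, CC[Si](Cl)(CC)CC
Why: Silylation under basic conditions protects the ionisation-prone doubly allylic carbinol and keeps the hydroxyl from consuming borane in the next step.

Step 14
Reactants: 26 triethylsilyl ether of 25
Product: 28 11-membered (8S,11S) triene bis-silyl ether, via alkylborane 27 (not isolated)
Conditions: Sia2BH (from BH3·THF and 2-methylbut-2-ene), THF, 0 °C; then slow addition to Pd(dppf)Cl2 (20 mol%), AsPh3 (40 mol%), Tl2CO3, THF/DMF/H2O, rt, final concentration about 1 mM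
Reagents that add atoms: none
Why: Disiamylborane adds anti-Markovnikov to the monosubstituted C4=C5 terminus of the C4–C7 diene (boron on C4), which a hindered dialkylborane attacks much faster than the 1,1-disubstituted C15=C16 terminus, the internal olefins or the iodoalkene, and the resulting homoallylic borane leaves C6=C7 in place. Zerovalent palladium then inserts into the C3–I bond, the base-activated borane transfers its unhindered primary C4 alkyl group in preference to the two secondary siamyl groups, and reductive elimination forms C3–C4; the closest known reaction type is the B-alkyl Suzuki–Miyaura macrocyclisation of an alkylborane onto an alkenyl iodide. The 11-membered ring closes through this single sp2–sp3 bond by reductive elimination from a 12-membered palladacycle, with retention at the alkenyl carbon, so that C1 and C4 end up cis on C2=C3. No stereocentre is formed and C8 and C11 are not touched. The step needs ring closure to outrun dimerisation, β-hydride elimination and 5-exo Heck insertion of the alkenylpalladium into C9=C10. Slow addition at high dilution, the quaternary C11 and the rigid olefins that pre-organise the chain, and fast transmetalation and reductive elimination at room temperature (Tl2CO3, wide-bite-angle dppf, AsPh3) are meant to secure this.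

Step 15
Reactants: 28 11-membered (8S,11S) triene bis-silyl ether
Product: 29 macrocyclic (8S,11S) C8 alcohol
Conditions: HF·pyridine, pyridine, THF, 0 °C
Reagents that add atoms: none
Why: Buffered fluoride cleaves the secondary triethylsilyl ether much faster than the primary tert-butyldiphenylsilyl ether and is not acidic enough to ionise the doubly allylic alcohol.

Step 16
Reactants: 29 macrocyclic (8S,11S) C8 alcohol
Product: 30 (6S,7S,8S,11S) epoxy alcohol
Conditions: VO(acac)2 (5 mol%), t-BuOOH (decane), CH2Cl2, 0 °C
Reagents that add atoms: tert-butyl hydroperoxide, CC(C)(C)OO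
Why: Hydroxyl-directed epoxidation: the vanadate ester of the C8 hydroxyl delivers oxygen to the more electron-rich trisubstituted C6=C7 olefin rather than to C9=C10 or the remote olefins, and minimising A(1,2) strain between the C7 methyl and C9 places the C8–H in the olefin plane, so that oxygen enters syn to the hydroxyl and gives the erythro epoxy alcohol, which has the oxirane configuration of the target.

Step 17
Reactants: 30 (6S,7S,8S,11S) epoxy alcohol; 31 3-methylbut-2-enoic acid
Product: 32 (6S,7R,8R,11S) C8 3-methylbut-2-enoate with C18 silyl ether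
Conditions: PPh3, DIAD, toluene, 0 °C → rt
Reagents that add atoms: none
Why: Mitsunobu esterification: the C8 hydroxyl is activated as its alkoxyphosphonium ion and displaced by the carboxylate in an SN2 process with inversion to (8R), allylic transposition to C10 being disfavoured by the adjacent quaternary C11; C6 and C7 are untouched (the C7 descriptor changes from S to R only through ligand priorities).

Step 18
Reactants: 32 (6S,7R,8R,11S) C8 3-methylbut-2-enoate with C18 silyl ether
Product: 33 target
Conditions: Bu4NF, AcOH, THF, 0 °C → rt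
Reagents that add atoms: none
Why: Fluoride cleaves the Si–O bond of the primary silyl ether; acetic acid buffering protects the ester from cleavage or migration and the oxirane from opening.

**Compound list**

1 | diallyl adipate | C=CCOC(=O)CCCCC(=O)OCC=C | starting material
2 | sodium enolate of allyl 2-oxocyclopentane-1-carboxylate | C=CCOC(=O)C1=C([O-])CCC1.[Na+] | intermediate (not isolated)
3 | allyl 1-methyl-2-oxocyclopentane-1-carboxylate (racemic) | C=CCOC(=O)C1(C)CCCC1=O | intermediate
4 | (2R)-2-allyl-2-methylcyclopentan-1-one | C=CC[C@]1(C)C(=O)CCC1 | intermediate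
5 | (2R)-2-(2,3-dihydroxypropyl)-2-methylcyclopentan-1-one (carbinol epimers) | OCC(O)C[C@]1(C)C(=O)CCC1 | intermediate (not isolated)
6 | 2-[(1R)-1-methyl-2-oxocyclopentyl]acetaldehyde | O=CC[C@]1(C)C(=O)CCC1 | intermediate
7 | diethyl (2-methylprop-2-en-1-yl)phosphonate | C=C(C)CP(=O)(OCC)OCC | starting material
8 | lithium salt of 7 (α-lithiated phosphonate) | [Li+].C=C(C)[CH-]P(=O)(OCC)OCC | intermediate (not isolated)
9 | (2R)-2-methyl-2-[(2E)-4-methylpenta-2,4-dien-1-yl]cyclopentan-1-one | C=C(C)/C=C/C[C@]1(C)C(=O)CCC1 | intermediate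
10 | lithium enolate of 9 | [Li+].C=C(C)/C=C/C[C@]1(C)C([O-])=CCC1 | intermediate (not isolated)
11 | (5S)-5-methyl-5-[(2E)-4-methylpenta-2,4-dien-1-yl]cyclopent-2-en-1-one | C=C(C)/C=C/C[C@]1(C)C(=O)C=CC1 | intermediate
12 | (3S)-3-methyl-3-[(2E)-4-methylpenta-2,4-dien-1-yl]-6-oxabicyclo[3.1.0]hexan-2-one (both epoxide diastereomers) | C=C(C)/C=C/C[C@]1(C)C(=O)C2OC2C1 | intermediate
13 | 2,4-dinitrobenzenesulfonylhydrazone of 12 | C=C(C)/C=C/C[C@]1(C)C(=NNS(=O)(=O)c2ccc(cc2[N+](=O)[O-])[N+](=O)[O-])C2OC2C1 | intermediate (not isolated)
14 | (3S,5E)-3-ethynyl-3,7-dimethylocta-5,7-dienal | C=C(C)/C=C/C[C@](C)(C#C)CC=O | intermediate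
15 | ethyl (triphenylphosphoranylidene)acetate | CCOC(=O)C=P(c1ccccc1)(c1ccccc1)c1ccccc1 | starting material
16 | ethyl iodo(triphenylphosphoranylidene)acetate | CCOC(=O)C(I)=P(c1ccccc1)(c1ccccc1)c1ccccc1 | intermediate (not isolated)
17 | ethyl (2Z,5S,7E)-5-ethynyl-2-iodo-5,9-dimethyldeca-2,7,9-trienoate | C=C(C)/C=C/C[C@](C)(C#C)C/C=C(\I)C(=O)OCC | intermediate
18 | (2Z,5S,7E)-5-ethynyl-2-iodo-5,9-dimethyldeca-2,7,9-trien-1-ol | C=C(C)/C=C/C[C@](C)(C#C)C/C=C(\I)CO | intermediate
19 | tert-butyl{[(2Z,5S,7E)-5-ethynyl-2-iodo-5,9-dimethyldeca-2,7,9-trien-1-yl]oxy}diphenylsilane | C=C(C)/C=C/C[C@](C)(C#C)C/C=C(\I)CO[Si](c1ccccc1)(c1ccccc1)C(C)(C)C | intermediate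
20 | acrolein | C=CC=O | starting material
21 | 2-(triphenylphosphoranylidene)propanal | CC(C=O)=P(c1ccccc1)(c1ccccc1)c1ccccc1 | starting material
22 | (2E)-2-methylpenta-2,4-dienal | C=C/C=C(\C)C=O | intermediate
23 | (E)-alkenyl(dicyclohexyl)borane from 19 (boron on C9) | C=C(C)/C=C/C[C@](C)(/C=C/B(C1CCCCC1)C1CCCCC1)C/C=C(\I)CO[Si](c1ccccc1)(c1ccccc1)C(C)(C)C | intermediate (not isolated)
24 | (E)-alkenyl(methyl)zinc from 19 (zinc on C9) | C=C(C)/C=C/C[C@](C)(/C=C/[Zn]C)C/C=C(\I)CO[Si](c1ccccc1)(c1ccccc1)C(C)(C)C | intermediate (not isolated)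
25 | acyclic (8S,11S) carbinol: C11 bears CH3, the (2E)-4-methylpenta-2,4-dienyl chain, the (Z)-CH2CH=C(I)CH2OTBDPS arm and the (E)-CH=CH–CH(OH)–C(CH3)=CH–CH=CH2 arm | C=C(C)/C=C/C[C@](C/C=C(\I)CO[Si](c1ccccc1)(c1ccccc1)C(C)(C)C)(C)/C=C/[C@H](O)/C(C)=C/C=C | intermediate
26 | triethylsilyl ether of 25 (cyclisation precursor) | C=C(C)/C=C/C[C@](C/C=C(\I)CO[Si](c1ccccc1)(c1ccccc1)C(C)(C)C)(C)/C=C/[C@H](O[Si](CC)(CC)CC)/C(C)=C/C=C | intermediate
27 | C4 bis(3-methylbutan-2-yl)borane of 26 | C=C(C)/C=C/C[C@](C/C=C(\I)CO[Si](c1ccccc1)(c1ccccc1)C(C)(C)C)(C)/C=C/[C@H](O[Si](CC)(CC)CC)/C(C)=C/CCB(C(C)C(C)C)C(C)C(C)C | intermediate (not isolated)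
28 | 11-membered (8S,11S) triene, C8 OTES, C18 OTBDPS (ring olefins: C2=C3 cis in ring, C6=C7 and C9=C10 E) | C=C(C)/C=C/C[C@]1(C)/C=C/[C@H](O[Si](CC)(CC)CC)/C(C)=C/CC/C(CO[Si](c2ccccc2)(c2ccccc2)C(C)(C)C)=C\C1 | intermediate
29 | macrocyclic (8S,11S) C8 alcohol, C18 OTBDPS | C=C(C)/C=C/C[C@]1(C)/C=C/[C@H](O)/C(C)=C/CC/C(CO[Si](c2ccccc2)(c2ccccc2)C(C)(C)C)=C\C1 | intermediate
30 | (6S,7S,8S,11S) 6,7-epoxy C8 alcohol, C18 OTBDPS | C=C(C)/C=C/C[C@]1(C)/C=C/[C@H](O)[C@]2(C)O[C@H]2CC/C(CO[Si](c3ccccc3)(c3ccccc3)C(C)(C)C)=C\C1 | intermediate
31 | 3-methylbut-2-enoic acid | CC(C)=CC(=O)O | starting material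
32 | (6S,7R,8R,11S) 6,7-epoxy C8 3-methylbut-2-enoate, C18 OTBDPS | C=C(C)/C=C/C[C@]1(C)/C=C/[C@@H](OC(=O)C=C(C)C)[C@]2(C)O[C@H]2CC/C(CO[Si](c3ccccc3)(c3ccccc3)C(C)(C)C)=C\C1 | intermediate
33 | target | C=C(C)/C=C/C[C@]1(C)/C=C/[C@@H](OC(=O)C=C(C)C)[C@]2(C)O[C@H]2CC/C(CO)=C\C1 | target

**Step count**

Total: 18 steps. Longest linear sequence: 17 steps (steps 1–10 and 12–18, from diallyl adipate); step 11 is a one-step side branch.

**Steps most likely to fail**

1. Step 14 (ring closure). The hydroboration may not discriminate cleanly between the two diene termini, and the alkenylpalladium iodide may be consumed by oligomerisation, β-hydride elimination or Heck insertion before the strained 11-membered ring closes.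
Fallback: C3–C4 is made by the same cross-coupling between two molecules and the ring is closed at C8–C9 by a zinc-mediated alkenyl addition. The fallback sets out from 19 and 22 and comes back to the route at 29. Aldehyde 22 is converted with HC(OMe)3/MeOH and catalytic pyridinium tosylate into (3E)-5,5-dimethoxy-4-methylpenta-1,3-diene F1. Its terminal olefin is hydroborated with 9-borabicyclo[3.3.1]nonane to the B-alkyl borane F2, where no second terminal olefin competes. F2 is coupled with iodide 19 (Pd(dppf)Cl2, AsPh3, Cs2CO3, DMF/THF/H2O, rt) to the alkynyl acetal F3. Mild hydrolysis (pyridinium tosylate, wet acetone) gives the ynal F4. Cy2BH adds to the terminal alkyne of F4 faster than it reduces the conjugated aldehyde, giving the alkenylborane F5. Slow addition of F5 to Me2Zn and (−)-MIB in toluene at high dilution closes the ring between C9 and C8 with the same Si-face selectivity as in step 12 and gives 29 after aqueous work-up.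

2. Step 17 (inversion at C8). Activation of the hindered C8 hydroxyl next to the fully substituted oxirane carbon may be slow, so that elimination, attack with allylic shift or esterification with retention through an acyloxyphosphonium pathway competes with the SN2 displacement.
Fallback: the configuration is corrected by oxidation and reduction instead of displacement. The fallback sets out from 30 and comes back at 32. Dess–Martin periodinane with NaHCO3 oxidises 30 to the epoxy enone F6. Reagent-controlled reduction with BH3·SMe2 and the oxazaborolidine catalyst ((S)-Me-CBS if the oxirane-bearing quaternary carbon acts as the large group) gives the (8R)-epoxy alcohol F7. Carbodiimide esterification of F7 with 31 (EDC, DMAP, CH2Cl2, 0 °C) gives 32.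

3. Step 16 (directed epoxidation). The ring conformation rather than A(1,2) strain may decide which face of C6=C7 the vanadium-bound peroxide reaches, giving poor or reversed facial selectivity, and epoxidation of C9=C10 may compete.
Fallback: substrate control is replaced by reagent control. The fallback sets out from 29 and comes back at 30, using Sharpless asymmetric epoxidation with Ti(OiPr)4, L-(+)-diisopropyl tartrate and t-BuOOH (4 Å sieves, CH2Cl2, −20 °C). For the (8S)-alcohol this tartrate is the matched one: it delivers oxygen to the required face of the trisubstituted allylic olefin and gives the same erythro epoxy alcohol, with no new intermediate.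

**Further compounds**

F1 | step 14 | (3E)-5,5-dimethoxy-4-methylpenta-1,3-diene | C=C/C=C(\C)C(OC)OC
F2 | step 14 | 9-[(3E)-5,5-dimethoxy-4-methylpent-3-en-1-yl]-9-borabicyclo[3.3.1]nonane | COC(OC)/C(C)=C/CCB1C2CCCC1CCC2
F3 | step 14 | acyclic alkynyl acetal with C3–C4 in place (C8 as dimethyl acetal, C9≡C10 alkyne, C18 OTBDPS) | C=C(C)/C=C/C[C@](C)(C#C)C/C=C(\CC/C=C(\C)C(OC)OC)CO[Si](c1ccccc1)(c1ccccc1)C(C)(C)C
F4 | step 14 | acyclic ynal (C8 aldehyde, C9≡C10 alkyne, C18 OTBDPS) | C=C(C)/C=C/C[C@](C)(C#C)C/C=C(\CC/C=C(\C)C=O)CO[Si](c1ccccc1)(c1ccccc1)C(C)(C)C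
F5 | step 14 | (E)-alkenyl(dicyclohexyl)borane of F4 (boron on C9) | C=C(C)/C=C/C[C@](C)(/C=C/B(C1CCCCC1)C1CCCCC1)C/C=C(\CC/C=C(\C)C=O)CO[Si](c1ccccc1)(c1ccccc1)C(C)(C)C
F6 | step 17 | (6S,7R,11S) 6,7-epoxy C8 ketone, C18 OTBDPS | C=C(C)/C=C/C[C@]1(C)/C=C/C(=O)[C@]2(C)O[C@H]2CC/C(CO[Si](c3ccccc3)(c3ccccc3)C(C)(C)C)=C\C1
F7 | step 17 | (6S,7S,8R,11S) 6,7-epoxy C8 alcohol, C18 OTBDPS | C=C(C)/C=C/C[C@]1(C)/C=C/[C@@H](O)[C@]2(C)O[C@H]2CC/C(CO[Si](c3ccccc3)(c3ccccc3)C(C)(C)C)=C\C1
F0 | step 16 | none | none
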